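The birch run, the richer of the two earlier flasks at 0.79 M against 0.045 M, ended at 40.0 min with 6% target and 2% over-reacted product, and two chemists read that end differently when asked about five new flasks.

| setting | oak | birch | south-west | north | south | south-east | north-west |
|---|---|---|---|---|---|---|---|
| substrate | 0.045 M | 0.79 M | 1.0 M | 0.080 M | 0.30 M | 0.20 M | 0.50 M |
| gas phase | 93 mM (held) | 93 mM (held) | 93 mM (held) | 93 mM (held) | 93 mM (held) | 93 mM (held) | 93 mM (held) |
| remark | run made earlier | run made earlier |  |  |  |  |  |
| time |  |  | 50 min | 50 min | 50 min | 50 min | 50 min |

| run | time / min | target / % | over-reacted product / % |
|---|---|---|---|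
| oak | 8.00 | 8 | 0 |
| oak | 20.0 | 14 | 12 |
| oak | 25.0 | 14 | 13 |
| oak | 40.0 | 10 | 38 |
| birch | 8.00 | 3 | 1 |
| birch | 20.0 | 2 | 0 |
| birch | 25.0 | 3 | 3 |
| birch | 40.0 | 6 | 2 |

(each reading ± 1.5 percentage points)

- the flasks put in order of share of target in all that became target or over-reacted product, best first, at 50 min (south-west / north / south / south-east / north-west)
- the share of target in all that became target or over-reacted product of the flask you put first, at 50 min
- the share of target in all that became target or over-reacted product of the flask you put last, at 50 min

- at the start none of the gas is dissolved
- steps under discussion: substrate + dissolved gas <-> target; dissolved gas + target -> over-reacted product; gas phase <-> dissolved gas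

One chemist, who made the forecast, follows the substrate: “More substrate therefore means lower fractional conversion and a better share.” So the forecast puts the flasks in the order south-west > north-west > south > south-east > north, with south-west at 81% and north at 22%.

I follow the gas. Each molecule of target holds one dissolved gas and each molecule of over-reacted product holds two, so the birch reading gives a gas uptake, the concentration of target plus 2 times that of over-reacted product, divided by the time, of 1.98 mM/min. The oak run took up 0.967 mM/min, about half of that, so I carry this uptake only to the rich south-west flask and leave north to the forecast. Over 50 min the uptake makes a budget of 98.8 mM for south-west. If I take its [target] at birch's 47.4 mM, a single reading with scatter 1.5 percentage points, then [over-reacted product] = (98.8 mM − 47.4 mM) / 2 = 25.7 mM. That makes the share of target, the selectivity, 64.9% in south-west, which is lower than the forecast's figure.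

The simulation gives the order south-west > north-west > south > south-east > north, with south-west at 62.9% and north at 23.0%.

    substrate + dissolved gas ⇌ target (K = 8.70 /M, k = 2.18 /M/min)
    dissolved gas + target → over-reacted product (k = 2.73 /M/min)
    gas phase ⇌ dissolved gas, rate k3*(csat - [dissolved gas]) (kL = 0.0294 /min)

The forecast's substrate reckoning stands in north, 22% against 23.0%, and its south-west figure is 18 points too high. At 50 min south-west holds 55.5 mM of target and has taken up 121 mM of gas, more than my budget. The neighbour of north charged with 0.20 M stands between oak and birch in substrate and holds 20.2 mM of target at 50 min, so I take the two read uptakes as two ends rather than carry one of them to it: over 50 min oak's uptake gives a share of 58.9% and birch's gives 33.9%. That flask took up 1.91 mM/min and gives 35.0%.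

The numbers in the tables are calculated with constants of no real substance.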